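The route disconnects C5–C6, the bond between the Z C4=C5 alkene and the allylic carbinol C6 that sits next to quaternary C7. A chromium/nickel-mediated alkenyl–aldehyde coupling forms this bond. It closes the nine-membered oxonene (ten-membered carbocycle) across the cis-2,5-disubstituted oxolane C7–O–C10 and creates the C6 hydroxyl, which later directs the epoxidation and becomes the lactone oxygen. The precursor is that oxolane with the non-enolisable C6 aldehyde on C7 and a Z-iodoalkenyl chain on C10; C8 is already methacryloylated, C12 is a silyl ether, and C1 is masked as a silylated carbinol so that the alkenylmetal cannot close a five-membered ring onto a ketone.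

Key step: step 21

Remark: atoms carry germacrane numbers (C1 carbonyl carbon, C4/C5 epoxide, C6 lactone carbinol, C7 spiro carbon, C8 ester carbinol, C10 methyl-bearing ether carbon, C11–C13 methylene lactone). The target is read as 4R,5S,6R,7S,8S,10R with a cis epoxide. The C1 carbinol is drawn as the 1S epimer expected from chelation-controlled reduction; either epimer converges on the target in the last step.

Step 1
Reactants: 1 (R)-linalool
Product: 3 (5R)-5-ethenyl-5-methyloxolan-2-one, via lactol 2 (not isolated)
Conditions: O3 (1 equiv), CH2Cl2–MeOH, −78 °C; Me2S, −78 °C to rt; evaporate; then PhI(OAc)2, TEMPO (10 mol %), CH2Cl2, rt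
Reagents that add atoms: ozone, [O-][O+]=O
Why: Ozone should attack the electron-rich trisubstituted alkene well before the vinyl group on the quaternary carbinol (selective ozonolysis), the hydroxy aldehyde closes to lactol 2, and oxoammonium oxidation of the lactol gives the lactone, with C10 taken unchanged from 1.

Step 2
Reactants: 3 (5R)-5-ethenyl-5-methyloxolan-2-one
Product: 5 (5R)-5-ethenyl-3-hydroxy-5-methyloxolan-2-one (both C3 epimers), via sodium enolate 4 (not isolated)
Conditions: NaN(SiMe3)2, THF, −78 °C; then 3-phenyl-2-(phenylsulfonyl)oxaziridine, −78 °C; AcOH quench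
Reagents that add atoms: 3-phenyl-2-(phenylsulfonyl)oxaziridine, O=S(=O)(c1ccccc1)N1OC1c1ccccc1
Why: Oxidation of the lactone enolate by the N-sulfonyloxaziridine (enolate α-hydroxylation) adds the oxygen that allows the carbonyl carbon to be excised later; the new C3 centre is not controlled because it is destroyed in step 5.

Step 3
Reactants: 5 (5R)-5-ethenyl-3-hydroxy-5-methyloxolan-2-one
Product: 6 (4R)-4-methylhex-5-ene-1,2,4-triol (both C2 epimers)
Conditions: LiAlH4, THF, 0 °C to rt
Reagents that add atoms: none
Why: Hydride reduction of the lactone with LiAlH4 opens it to the terminal 1,2-diol needed for glycol cleavage, and no stereocentre is formed.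

Step 4
Reactants: 7 ethyl (triphenyl-λ5-phosphanylidene)acetate
Product: 8 ethyl bromo(triphenyl-λ5-phosphanylidene)acetate
Conditions: N-bromosuccinimide, CH2Cl2, −20 °C to rt
Reagents that add atoms: N-bromosuccinimide, O=C1CCC(=O)N1Br
Why: Electrophilic bromination of the stabilised ylide, followed by deprotonation of the bromophosphonium ion by succinimide anion, should give the isolable α-bromo ylide (ylide halogenation).

Step 5
Reactants: 6 (4R)-4-methylhex-5-ene-1,2,4-triol; 8 ethyl bromo(triphenyl-λ5-phosphanylidene)acetate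
Product: 10 ethyl (2Z,5R)-2-bromo-5-hydroxy-5-methylhepta-2,6-dienoate, via aldehyde 9 (not isolated)
Conditions: NaIO4 on wet silica, CH2Cl2, rt; filter; then 8 (2.5 equiv), CH2Cl2, 0 °C to rt
Reagents that add atoms: none
Why: Periodate glycol cleavage removes the terminal carbon as formaldehyde, and the sensitive β-hydroxy aldehyde 9 is trapped at once by Wittig olefination with the stabilised bromo ylide (in excess, to cover the formaldehyde), which places the ester trans to the chain and should therefore give mainly the Z bromoalkene with Br cis to C9.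

Step 6
Reactants: 11 2-bromoprop-2-en-1-ol
Product: 12 [(2-bromoprop-2-en-1-yl)oxy](tert-butyl)dimethylsilane
Conditions: t-BuMe2SiCl, imidazole, CH2Cl2, 0 °C to rt
Reagents that add atoms: tert-butyldimethylsilyl chloride, CC(C)(C)[Si](C)(C)Cl
Why: Standard silylation of the primary allylic alcohol protects the future C12 oxygen.

Step 7
Reactants: 12 [(2-bromoprop-2-en-1-yl)oxy](tert-butyl)dimethylsilane
Product: 13 tert-butyldimethyl{[2-(4,4,5,5-tetramethyl-1,3,2-dioxaborolan-2-yl)prop-2-en-1-yl]oxy}silane
Conditions: bis(pinacolato)diboron, PdCl2(PPh3)2 (3 mol %), PPh3, KOPh, toluene, 50 °C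
Reagents that add atoms: bis(pinacolato)diboron, CC1(C)OB(OC1(C)C)B1OC(C)(C)C(C)(C)O1
Why: Miyaura borylation with a phenoxide base, the variant suited to 1-alkenyl halides, should convert the alkenyl bromide into the 1,1-disubstituted alkenylboronate that carries C11, C12 and C13.

Step 8
Reactants: 10 ethyl (2Z,5R)-2-bromo-5-hydroxy-5-methylhepta-2,6-dienoate; 13 alkenylboronate
Product: 14 ethyl (2E,5R)-2-{3-[(tert-butyldimethylsilyl)oxy]prop-1-en-2-yl}-5-hydroxy-5-methylhepta-2,6-dienoate
Conditions: PdCl2(dppf) (5 mol %), K3PO4, THF–H2O, rt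
Reagents that add atoms: none
Why: Suzuki–Miyaura coupling of the activated α-bromo enoate proceeds with retention at both partners, so C11 arrives cis to C9, and at room temperature with aqueous base transmetalation should outrun insertion of the remote vinyl group into the alkenylpalladium intermediate.

Step 9
Reactants: 14 dienoate
Product: 15 (2E,5R)-2-{3-[(tert-butyldimethylsilyl)oxy]prop-1-en-2-yl}-5-methylhepta-2,6-diene-1,5-diol
Conditions: i-Bu2AlH, CH2Cl2, −78 to 0 °C
Reagents that add atoms: none
Why: i-Bu2AlH reduces the conjugated ester in a 1,2 sense to the primary allylic alcohol needed for directed epoxidation, leaving the alkenes and the silyl ether untouched.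

Step 10
Reactants: 15 dienediol
Product: 17 (2R,3S,5R)-2-{3-[(tert-butyldimethylsilyl)oxy]prop-1-en-2-yl}-5-ethenyl-2-(hydroxymethyl)-5-methyloxolan-3-ol, via epoxy diol 16 (not isolated)
Conditions: Ti(OiPr)4 (cat.), L-(+)-diisopropyl tartrate, t-BuOOH, 4 Å sieves, CH2Cl2, −25 °C; work-up; then camphorsulfonic acid (10 mol %), CH2Cl2, 0 °C
Reagents that add atoms: tert-butyl hydroperoxide, CC(C)(C)OO
Why: Sharpless asymmetric epoxidation of the primary E-allylic alcohol with the L-(+)-tartrate catalyst should give the (7S,8S) epoxide irrespective of the remote C10 centre, and acid then lets the tertiary C10 hydroxyl open this vinyl epoxide at the tertiary allylic C7 with inversion (5-endo hydroxy-epoxide cyclisation, favoured by the adjacent π system over 4-exo attack at C8), which sets C7 and C8 of the oxolane together.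

Step 11
Reactants: 17 oxolane diol
Product: 18 C6,C8-dibenzoate of 17
Conditions: PhCOCl, pyridine, DMAP (cat.), CH2Cl2, 0 °C to rt
Reagents that add atoms: benzoyl chloride, O=C(Cl)c1ccccc1
Why: DMAP-catalysed acylation protects both hydroxyls as non-enolisable esters that survive the Wacker oxidation and the enolate alkylation and are later removed reductively.

Step 12
Reactants: 18 dibenzoate
Product: 19 methyl ketone (C10 vinyl converted into acetyl)
Conditions: PdCl2 (10 mol %), CuCl (co-catalyst), O2 (1 atm), DMF–H2O (7:1), rt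
Reagents that add atoms: water, O
Why: Tsuji–Wacker oxidation converts only the monosubstituted alkene (the 1,1-disubstituted C11=C13 alkene is inert), and with no allylic hydrogen at C10 and a hindered ring oxygen that binds divalent palladium poorly, Markovnikov attack of water should give the methyl ketone.

Step 13
Reactants: 20 prop-2-yn-1-ol
Product: 22 (2Z)-3-iodo-2-methylprop-2-en-1-ol, via alkenylmagnesium alkoxide 21 (not isolated)
Conditions: CH3MgBr (2.5 equiv), CuI (10 mol %), THF, 0 °C to rt; then I2, −10 °C
Reagents that add atoms: methylmagnesium bromide, C[Mg]Br; iodine, [I][I]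
Why: Copper-catalysed anti-carbomagnesiation of the propargylic alkoxide passes through a five-membered magnesium chelate that fixes magnesium cis to the CH2O group, and iodinolysis with retention gives the Z iodoalkene.

Step 14
Reactants: 22 (2Z)-3-iodo-2-methylprop-2-en-1-ol
Product: 23 (1Z)-3-bromo-1-iodo-2-methylprop-1-ene
Conditions: CBr4, PPh3, CH2Cl2, 0 °C
Reagents that add atoms: carbon tetrabromide, BrC(Br)(Br)Br
Why: Appel bromination converts the primary allylic alcohol into the bromide under neutral conditions without touching the alkenyl iodide or its geometry.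

Step 15
Reactants: 19 methyl ketone; 23 (1Z)-3-bromo-1-iodo-2-methylprop-1-ene
Product: 25 (4Z)-5-iodo-4-methylpent-4-enoyl ketone (19 alkylated at the acetyl methyl), via lithium enolate 24 (not isolated)
Conditions: LiN(SiMe3)2, THF, −78 °C; then 23, −78 to −30 °C
Reagents that add atoms: none
Why: The methyl ketone can enolise only toward C2 because C10 is quaternary, and SN2 alkylation of its lithium enolate by the reactive allylic bromide (ketone enolate alkylation) forms C2–C3 with the Z iodoalkene intact, the benzoates having no α-hydrogen and not being attacked by the amide base at −78 °C.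

Step 16
Reactants: 25 iodoalkenyl ketone
Product: 26 (1S)-carbinol
Conditions: Zn(BH4)2, Et2O, −20 °C
Reagents that add atoms: none
Why: Zn(BH4)2 reduces the α-alkoxy ketone through a chelate between the carbonyl and the ring oxygen (Cram-chelate control), so hydride should arrive from the methyl-bearing face of C10 and give mainly the 1S alcohol; this centre only masks C1 and is removed in step 24.

Step 17
Reactants: 26 (1S)-carbinol
Product: 27 C1 triethylsilyl ether of 26
Conditions: Et3SiOTf, 2,6-lutidine, CH2Cl2, −78 °C
Reagents that add atoms: triethylsilyl trifluoromethanesulfonate, CC[Si](CC)(CC)OS(=O)(=O)C(F)(F)F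
Why: Silylation of the hindered secondary alcohol with the silyl triflate masks C1 as a group that organochromium reagents do not touch and that fluoride removes at the end.

Step 18
Reactants: 27 silyl ether dibenzoate
Product: 28 C6,C8-diol
Conditions: i-Bu2AlH, CH2Cl2, −78 °C
Reagents that add atoms: none
Why: Reductive cleavage of both benzoates with i-Bu2AlH at low temperature frees the C6 and C8 hydroxyls while the silyl ethers and the alkenyl iodide stay intact.

Step 19
Reactants: 28 C6,C8-diol
Product: 29 C6 aldehyde with free C8 hydroxyl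
Conditions: PhI(OAc)2, TEMPO (20 mol %), CH2Cl2, rt
Reagents that add atoms: none
Why: Oxoammonium oxidation is selective for the primary neopentyl alcohol over the hindered secondary C8 hydroxyl and stops at the aldehyde, which cannot enolise or eliminate because C7 is quaternary.

Step 20
Reactants: 29 hydroxy aldehyde; 30 methacryloyl chloride
Product: 31 C8 methacrylate (cyclisation precursor)
Conditions: Et3N, DMAP (cat.), CH2Cl2, 0 °C to rt
Reagents that add atoms: none
Why: DMAP-catalysed acylation of the remaining C8 hydroxyl installs the methacrylate after all strongly basic steps, and the non-enolisable aldehyde is inert to these conditions.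

Step 21
Reactants: 31 cyclisation precursor
Product: 32 bridged Z-oxonene allylic alcohol (1S,4Z,6R,7R,8S,10R)
Conditions: CrCl2 (10 equiv), NiCl2 (2 mol % of the chromium), degassed DMSO–THF, rt, slow addition of 31 to 2 mM
Reagents that add atoms: none
Why: NiCl2 is reduced by CrCl2 to zerovalent nickel, which inserts into the C5–I bond and passes the alkenyl group to trivalent chromium with retention of the Z geometry; the alkenylchromium then adds to the C6 aldehyde. The closest known reaction type is the Nozaki–Hiyama–Kishi macrocyclisation of alkenyl iodides onto aldehydes, which is established for eight- to ten-membered rings, among them oxonenes of 2,5-bridged oxolanes. The one ring formed is the nine-membered oxonene (equally the ten-membered carbocycle C1–C10), closed end to end in an exo-trig mode at the aldehyde carbon, with the cis-2,5 substitution of the oxolane holding both arms on one face. The new stereocentre C6 is under substrate control: a polar Felkin–Anh approach anti to the C7–O bond, with the flat C11 alkenyl group rather than the branched C8 beside the incoming C5, should give the 6R alcohol. The step needs chemoselectivity for the aldehyde and closure over dimerisation: C1 is a silylated carbinol so no ketone can capture the alkenylchromium in a five-membered closure, the aldehyde on quaternary C7 cannot enolise, esters and silyl ethers are inert to organochromium reagents, and high dilution suppresses intermolecular coupling.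

Step 22
Reactants: 32 allylic alcohol
Product: 33 4,5-epoxy alcohol (1S,4R,5S,6R,7R,8S,10R)
Conditions: VO(acac)2 (10 mol %), t-BuOOH, CH2Cl2, 0 °C
Reagents that add atoms: tert-butyl hydroperoxide, CC(C)(C)OO
Why: In this hydroxyl-directed epoxidation the vanadium-bound C6 alkoxide delivers the peroxide oxygen only to the neighbouring C4=C5 alkene and syn to the hydroxyl, which in medium-ring Z-allylic alcohols gives the cis (erythro) epoxy alcohol, here the 4R,5S epoxide; the methacrylate and the remote 1,1-disubstituted alkene are not touched.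

Step 23
Reactants: 33 epoxy alcohol
Product: 34 C1,C6,C12-triol
Conditions: HF·pyridine, pyridine, THF, 0 °C to rt
Reagents that add atoms: none
Why: Pyridine-buffered HF·pyridine removes the triethylsilyl ether and the primary tert-butyldimethylsilyl ether (fluoride desilylation) under conditions mild enough to spare the epoxide and the methacrylate.

Step 24
Reactants: 34 triol
Product: 36 target CNP0241021.1, via hydroxy lactone 35 (not isolated)
Conditions: PhI(OAc)2, TEMPO (20 mol %), NaHCO3, CH2Cl2, rt; then Dess–Martin periodinane, rt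
Reagents that add atoms: none
Why: The oxoammonium oxidant takes only the primary allylic alcohol to the enal, which the C6 hydroxyl captures as a five-membered lactol that is oxidised on to the α-methylene lactone (oxidative lactonisation of a 1,4-diol), and Dess–Martin periodinane added to the same flask then oxidises the now unique C1 carbinol to the ketone, with bicarbonate keeping the medium neutral so that the free C1 hydroxyl does not open the epoxide.

Compound list
1 | (R)-linalool | C=C[C@](C)(O)CCC=C(C)C | starting material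
2 | (5R)-5-ethenyl-5-methyloxolan-2-ol (anomers) | C=C[C@@]1(C)CCC(O)O1 | intermediate
3 | (5R)-5-ethenyl-5-methyloxolan-2-one | C=C[C@@]1(C)CCC(=O)O1 | intermediate
4 | sodium enolate of 3 | C=C[C@@]1(C)CC=C(O[Na])O1 | intermediate
5 | (5R)-5-ethenyl-3-hydroxy-5-methyloxolan-2-one (both C3 epimers) | C=C[C@@]1(C)CC(O)C(=O)O1 | intermediate
6 | (4R)-4-methylhex-5-ene-1,2,4-triol (both C2 epimers) | C=C[C@](C)(O)CC(O)CO | intermediate
7 | ethyl (triphenyl-λ5-phosphanylidene)acetate | CCOC(=O)C=P(c1ccccc1)(c1ccccc1)c1ccccc1 | starting material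
8 | ethyl bromo(triphenyl-λ5-phosphanylidene)acetate | CCOC(=O)C(Br)=P(c1ccccc1)(c1ccccc1)c1ccccc1 | intermediate
9 | (3R)-3-hydroxy-3-methylpent-4-enal | C=C[C@](C)(O)CC=O | intermediate
10 | ethyl (2Z,5R)-2-bromo-5-hydroxy-5-methylhepta-2,6-dienoate | C=C[C@](C)(O)C/C=C(\Br)C(=O)OCC | intermediate
11 | 2-bromoprop-2-en-1-ol | C=C(Br)CO | starting material
12 | [(2-bromoprop-2-en-1-yl)oxy](tert-butyl)dimethylsilane | C=C(Br)CO[Si](C)(C)C(C)(C)C | intermediate
13 | tert-butyldimethyl{[2-(4,4,5,5-tetramethyl-1,3,2-dioxaborolan-2-yl)prop-2-en-1-yl]oxy}silane | C=C(CO[Si](C)(C)C(C)(C)C)B1OC(C)(C)C(C)(C)O1 | intermediate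
14 | ethyl (2E,5R)-2-{3-[(tert-butyldimethylsilyl)oxy]prop-1-en-2-yl}-5-hydroxy-5-methylhepta-2,6-dienoate | C=C[C@](C)(O)C/C=C(\C(=C)CO[Si](C)(C)C(C)(C)C)C(=O)OCC | intermediate
15 | (2E,5R)-2-{3-[(tert-butyldimethylsilyl)oxy]prop-1-en-2-yl}-5-methylhepta-2,6-diene-1,5-diol | C=C[C@](C)(O)C/C=C(\C(=C)CO[Si](C)(C)C(C)(C)C)CO | intermediate
16 | [(2S,3S)-2-{3-[(tert-butyldimethylsilyl)oxy]prop-1-en-2-yl}-3-[(2R)-2-hydroxy-2-methylbut-3-en-1-yl]oxiran-2-yl]methanol | C=C[C@](C)(O)C[C@@H]1O[C@]1(CO)C(=C)CO[Si](C)(C)C(C)(C)C | intermediate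
17 | (2R,3S,5R)-2-{3-[(tert-butyldimethylsilyl)oxy]prop-1-en-2-yl}-5-ethenyl-2-(hydroxymethyl)-5-methyloxolan-3-ol | O[C@H]1C[C@](C)(C=C)O[C@]1(C(=C)CO[Si](C)(C)C(C)(C)C)CO | intermediate
18 | dibenzoate of 17 (benzoates on the ring hydroxyl and the hydroxymethyl group; 2R,3S,5R) | O=C(O[C@H]1C[C@](C)(C=C)O[C@]1(C(=C)CO[Si](C)(C)C(C)(C)C)COC(=O)c1ccccc1)c1ccccc1 | intermediate
19 | methyl ketone: 5-acetyl analogue of 18 (2R,3S,5R) | O=C(O[C@H]1C[C@](C)(C(C)=O)O[C@]1(C(=C)CO[Si](C)(C)C(C)(C)C)COC(=O)c1ccccc1)c1ccccc1 | intermediate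
20 | prop-2-yn-1-ol | C#CCO | starting material
21 | (Z)-bromomagnesium 3-(bromomagnesio)-2-methylprop-2-en-1-olate | Br[Mg]OC/C(C)=C\[Mg]Br | intermediate
22 | (2Z)-3-iodo-2-methylprop-2-en-1-ol | OC/C(C)=C\I | intermediate
23 | (1Z)-3-bromo-1-iodo-2-methylprop-1-ene | BrC/C(C)=C\I | intermediate
24 | lithium enolate of 19 | O=C(O[C@H]1C[C@](C)(C(=C)O[Li])O[C@]1(C(=C)CO[Si](C)(C)C(C)(C)C)COC(=O)c1ccccc1)c1ccccc1 | intermediate
25 | 5-[(4Z)-5-iodo-4-methylpent-4-enoyl] analogue of 18 (2R,3S,5R) | O=C(O[C@H]1C[C@](C)(C(=O)CC/C(C)=C\I)O[C@]1(C(=C)CO[Si](C)(C)C(C)(C)C)COC(=O)c1ccccc1)c1ccccc1 | intermediate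
26 | 5-[(1S,4Z)-1-hydroxy-5-iodo-4-methylpent-4-en-1-yl] analogue of 18 | O=C(O[C@H]1C[C@](C)([C@@H](O)CC/C(C)=C\I)O[C@]1(C(=C)CO[Si](C)(C)C(C)(C)C)COC(=O)c1ccccc1)c1ccccc1 | intermediate
27 | C1 triethylsilyl ether of 26 | O=C(O[C@H]1C[C@](C)([C@@H](O[Si](CC)(CC)CC)CC/C(C)=C\I)O[C@]1(C(=C)CO[Si](C)(C)C(C)(C)C)COC(=O)c1ccccc1)c1ccccc1 | intermediate
28 | (2R,3S,5R)-2-{3-[(tert-butyldimethylsilyl)oxy]prop-1-en-2-yl}-2-(hydroxymethyl)-5-{(1S,4Z)-5-iodo-4-methyl-1-[(triethylsilyl)oxy]pent-4-en-1-yl}-5-methyloxolan-3-ol | O[C@H]1C[C@](C)([C@@H](O[Si](CC)(CC)CC)CC/C(C)=C\I)O[C@]1(C(=C)CO[Si](C)(C)C(C)(C)C)CO | intermediate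
29 | (2S,3S,5R)-2-{3-[(tert-butyldimethylsilyl)oxy]prop-1-en-2-yl}-3-hydroxy-5-{(1S,4Z)-5-iodo-4-methyl-1-[(triethylsilyl)oxy]pent-4-en-1-yl}-5-methyloxolane-2-carbaldehyde | O[C@H]1C[C@](C)([C@@H](O[Si](CC)(CC)CC)CC/C(C)=C\I)O[C@]1(C(=C)CO[Si](C)(C)C(C)(C)C)C=O | intermediate
30 | methacryloyl chloride | C=C(C)C(Cl)=O | starting material
31 | cyclisation precursor: 3-O-methacrylate of 29 (1S,7S,8S,10R; Z-iodoalkene) | C=C(C)C(=O)O[C@H]1C[C@](C)([C@@H](O[Si](CC)(CC)CC)CC/C(C)=C\I)O[C@]1(C(=C)CO[Si](C)(C)C(C)(C)C)C=O | intermediate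
32 | bridged Z-oxonene: 7,10-epoxygermacra-4(Z),11(13)-diene with 6-hydroxy, 8-methacryloyloxy, 1-(triethylsilyl)oxy and 12-(tert-butyldimethylsilyl)oxy groups (1S,6R,7R,8S,10R) | C=C(C)C(=O)O[C@H]1C[C@@]2(C)O[C@]1(C(=C)CO[Si](C)(C)C(C)(C)C)[C@H](O)/C=C(C)\CC[C@@H]2O[Si](CC)(CC)CC | intermediate
33 | 4,5-epoxide of 32 (1S,4R,5S,6R,7R,8S,10R) | C=C(C)C(=O)O[C@H]1C[C@@]2(C)O[C@]1(C(=C)CO[Si](C)(C)C(C)(C)C)[C@H](O)[C@@H]3O[C@]3(C)CC[C@@H]2O[Si](CC)(CC)CC | intermediate
34 | 1,6,12-triol from 33 (1S,4R,5S,6R,7R,8S,10R) | C=C(C)C(=O)O[C@H]1C[C@@]2(C)O[C@]1(C(=C)CO)[C@H](O)[C@@H]3O[C@]3(C)CC[C@@H]2O | intermediate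
35 | 1-hydroxy α-methylene lactone (1S,4R,5S,6R,7S,8S,10R) | C=C(C)C(=O)O[C@H]1C[C@@]2(C)O[C@@]13C(=C)C(=O)O[C@@H]3[C@@H]1O[C@]1(C)CC[C@@H]2O | intermediate
36 | CNP0241021.1 (4R,5S,6R,7S,8S,10R) | C=C(C)C(=O)O[C@H]1C[C@@]2(C)O[C@@]13C(=C)C(=O)O[C@@H]3[C@@H]1O[C@]1(C)CCC2=O | target

Total step count: 24. Longest linear sequence: 19 steps (1, 2, 3, 5, 8–12, 15–24).

Steps most likely to fail

Step 21 (ring closure). Medium-ring strain may override the Felkin–Anh preference, so that the alkenylchromium adds to the wrong aldehyde face; slow closure may also lose material to reduction of the C–I bond and to dimers. The fallback sets out from 32 obtained as a C6 epimer mixture. Dess–Martin oxidation should give the Z-enone F1, and C6 is then set by a reagent-controlled Corey–Bakshi–Shibata reduction ((S)-2-methyl-CBS-oxazaborolidine, catecholborane, −78 °C, with C7 as the large group; the enantiomeric catalyst if the alkene proves the larger group). This comes back to 32.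

Step 10 (epoxidation and oxolane closure). The 2-alkenyl epoxide 16 may open unselectively in the Lewis-acidic titanium medium, by ionisation at the tertiary allylic C7 with loss of the inversion. The fallback sets out from 15. Selective silylation of the primary hydroxyl (Et3SiCl, imidazole) should give the triethylsilyl ether F2. This is epoxidised without metal and under buffered conditions by the dioxirane from the L-fructose-derived (enantiomeric Shi) ketone and Oxone, to give the (7S,8S) epoxide F3. Closure with camphorsulfonic acid at −40 °C gives the oxolane F4, and PPTS in methanol removes the triethylsilyl group to come back to 17.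

Step 22 (directed epoxidation). Oxygen may be delivered to the wrong alkene face in the bridged ring, and in steps 23–24 the freed C1 hydroxyl may open the epoxide across the ring.

Further compounds
F1 | step 21 | Z-enone: 6-oxo analogue of 32 | C=C(C)C(=O)O[C@H]1C[C@@]2(C)O[C@]1(C(=C)CO[Si](C)(C)C(C)(C)C)C(=O)/C=C(C)\CC[C@@H]2O[Si](CC)(CC)CC
F2 | step 10 | primary triethylsilyl ether of 15 | C=C[C@](C)(O)C/C=C(\C(=C)CO[Si](C)(C)C(C)(C)C)CO[Si](CC)(CC)CC
F3 | step 10 | (7S,8S) epoxide of F2 | C=C[C@](C)(O)C[C@@H]1O[C@]1(CO[Si](CC)(CC)CC)C(=C)CO[Si](C)(C)C(C)(C)C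
F4 | step 10 | C6 triethylsilyl ether of 17 | O[C@H]1C[C@](C)(C=C)O[C@]1(C(=C)CO[Si](C)(C)C(C)(C)C)CO[Si](CC)(CC)CC
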